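The route rests on disconnecting the C4–C4a bond (benzylic CH2 to arene) of the dihydro ring B of the 3,4-dihydronaphthalen-2-yl ketone. The C3 stereocentre carries two CH2 groups, C4 and the hydroxymethyl carbon, which are the enantiotopic arms of an oxetane, and C4a lies para to the C7 phenol OH. A chiral Brønsted acid therefore lets the phenol ring of an achiral (E)-2-(oxetan-3-yl)chalcone, an isomer of the target, open the oxetane by Friedel–Crafts attack. This one operation closes ring B, sets the only stereocentre and frees the CH2OH group. The chalcone is assembled from acetovanillone, oxetan-3-one and isovanillin by two aldol condensations.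

Key step: step 7

Numbering used for the target: C1 is the vinyl CH, C2 carries the aroyl group, C3 is the stereocentre, C4 is the ring CH2, C6 carries OMe and C7 carries OH; the stereocentre is R.

Assumption: the sense of induction of the chiral acid cannot be predicted with confidence; the enantiomer of the catalyst that favours the (R)-product is used in step 7.

Step 1
Reactants: 1 acetovanillone (1-(4-hydroxy-3-methoxyphenyl)ethan-1-one)
Product: 2 1-[4-(tert-butyldimethylsilyloxy)-3-methoxyphenyl]ethan-1-one
Conditions: TBSCl, imidazole, DMF, rt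
Reagents that add atoms: tert-butyldimethylsilyl chloride (TBSCl), CC(C)(C)[Si](C)(C)Cl
Why: Imidazole-promoted O-silylation of the phenol (silyl ether protection) masks the acidic OH so that the methyl ketone can be enolised in step 2; no stereocentre is involved.

Step 2
Reactants: 2 1-[4-(tert-butyldimethylsilyloxy)-3-methoxyphenyl]ethan-1-one; 3 oxetan-3-one
Product: 7 1-[4-(tert-butyldimethylsilyloxy)-3-methoxyphenyl]-2-(oxetan-3-ylidene)ethan-1-one, via lithium enolate 4 (not isolated), via lithium aldolate 5 (not isolated), via tertiary mesylate 6 (not isolated)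
Conditions: LDA, THF, −78 °C; then 3; then MsCl, Et3N, −78 °C to rt
Reagents that add atoms: none
Why: Directed aldol addition of the lithium enolate to the strained, highly electrophilic ketone of oxetan-3-one, then mesylation of the aldolate and E1cB elimination (aldol condensation in one flask) should give the enone, whose alkene has no geometry because the two ring arms are identical.

Step 3
Reactants: 7 1-[4-(tert-butyldimethylsilyloxy)-3-methoxyphenyl]-2-(oxetan-3-ylidene)ethan-1-one
Product: 8 1-[4-(tert-butyldimethylsilyloxy)-3-methoxyphenyl]-2-(oxetan-3-yl)ethan-1-one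
Conditions: H2 (1 atm), Pd/C, EtOAc, rt, stopped after one equivalent of H2
Reagents that add atoms: none
Why: Heterogeneous catalytic hydrogenation should saturate the strained, electron-poor exocyclic alkene well before it touches the electron-rich aryl ketone, the aryl silyl ether or the oxetane, and the new oxetane C3 carries two identical arms, so no stereocentre arises.

Step 4
Reactants: 9 isovanillin (3-hydroxy-4-methoxybenzaldehyde)
Product: 10 3-(tert-butyldimethylsilyloxy)-4-methoxybenzaldehyde
Conditions: TBSCl, imidazole, DMF, rt
Reagents that add atoms: tert-butyldimethylsilyl chloride (TBSCl), CC(C)(C)[Si](C)(C)Cl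
Why: Imidazole-promoted O-silylation of the phenol (silyl ether protection) removes the acidic proton that would quench the enolate in step 5.

Step 5
Reactants: 8 1-[4-(tert-butyldimethylsilyloxy)-3-methoxyphenyl]-2-(oxetan-3-yl)ethan-1-one; 10 3-(tert-butyldimethylsilyloxy)-4-methoxybenzaldehyde
Product: 14 (E)-1-[4-(tert-butyldimethylsilyloxy)-3-methoxyphenyl]-3-[3-(tert-butyldimethylsilyloxy)-4-methoxyphenyl]-2-(oxetan-3-yl)prop-2-en-1-one, via lithium enolate 11 (not isolated), via lithium aldolate 12 (not isolated), via benzylic mesylate 13 (not isolated)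
Conditions: LDA, THF, −78 °C; then 10; then MsCl, Et3N, −78 to 0 °C; then DBU, rt
Reagents that add atoms: none
Why: Directed aldol addition of the lithium enolate of 8 to the non-enolisable aldehyde 10, mesylation and base-induced E1cB elimination (aldol condensation) should give the trisubstituted enone, the (E)-isomer (aryl trans to the bulky aroyl group, cis to the oxetane) being the more stable one and favoured by the enolate-mediated elimination; both aldol stereocentres are destroyed.

Step 6
Reactants: 14 (E)-1-[4-(tert-butyldimethylsilyloxy)-3-methoxyphenyl]-3-[3-(tert-butyldimethylsilyloxy)-4-methoxyphenyl]-2-(oxetan-3-yl)prop-2-en-1-one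
Product: 15 (E)-1-(4-hydroxy-3-methoxyphenyl)-3-(3-hydroxy-4-methoxyphenyl)-2-(oxetan-3-yl)prop-2-en-1-one
Conditions: TBAF, AcOH, THF, 0 °C
Reagents that add atoms: none
Why: Fluoride-induced cleavage of both aryl silyl ethers (desilylation), buffered with acetic acid so that no free phenoxide attacks the enone, should leave the oxetane and the alkene geometry untouched.

Step 7
Reactants: 15 (E)-1-(4-hydroxy-3-methoxyphenyl)-3-(3-hydroxy-4-methoxyphenyl)-2-(oxetan-3-yl)prop-2-en-1-one
Product: 16 [(3R)-7-hydroxy-3-(hydroxymethyl)-6-methoxy-3,4-dihydronaphthalen-2-yl](4-hydroxy-3-methoxyphenyl)methanone (target)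
Conditions: 3,3'-bis(2,4,6-triisopropylphenyl)-1,1'-binaphthyl-2,2'-diyl N-triflylphosphoramide (10 mol %, antipode chosen for the (3R)-product), CH2Cl2/PhMe 1:1 (0.01 M), rt
Reagents that add atoms: none
Why: Proposed new method: the chiral acid protonates the oxetane oxygen of 15 (the most basic site) inside its chiral pocket, C6 of the 3-hydroxy-4-methoxyphenyl ring (para to the free OH) attacks one of the two enantiotopic oxetane CH2 carbons in an SN2-like Friedel–Crafts alkylation, and rearomatisation returns the proton, the cleaved C–O bond appearing as the CH2OH group. The closest known reaction types are the chiral phosphoric acid-catalysed desymmetrisation of 3-substituted oxetanes by tethered O, N and S nucleophiles and the Lewis acid-catalysed intramolecular Friedel–Crafts opening of oxetanes by electron-rich arenes; a phenol carbon as the nucleophile in the enantioselective variant is the untested element. Ring B closes in the 6-exo-tet mode, which the (E)-alkene makes possible by holding the arene and the oxetane cis on the C=C bond. The C3 stereocentre is under catalyst control: the chiral counter-anion, bound to the oxetanium O–H and to a phenol O–H, decides which CH2–O bond is broken, and attack on the arm that leads to the (R)-product is required. The step needs attack from C6 rather than C2 of the arene (C2 is flanked by the vinyl group and the OH), carbon rather than oxygen alkylation (no phenol oxygen can reach the oxetane within the molecule and high dilution suppresses intermolecular etherification) and arene attack in preference to 5-exo capture by the ketone oxygen (a much weaker base and nucleophile than the oxetane, and an oxocarbenium ion formed that way can still be opened at the same CH2 by the arene). No protecting group is present, so the isomerisation should deliver the target directly.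

Compound list
1 | acetovanillone, 1-(4-hydroxy-3-methoxyphenyl)ethan-1-one | CC(=O)c1ccc(O)c(OC)c1 | starting material
2 | 1-[4-(tert-butyldimethylsilyloxy)-3-methoxyphenyl]ethan-1-one | CC(=O)c1ccc(O[Si](C)(C)C(C)(C)C)c(OC)c1 | intermediate
3 | oxetan-3-one | O=C1COC1 | starting material
4 | lithium enolate of 2, lithium 1-[4-(tert-butyldimethylsilyloxy)-3-methoxyphenyl]ethen-1-olate (not isolated) | [Li+].[O-]C(=C)c1ccc(O[Si](C)(C)C(C)(C)C)c(OC)c1 | intermediate
5 | lithium aldolate, lithium 3-{2-[4-(tert-butyldimethylsilyloxy)-3-methoxyphenyl]-2-oxoethyl}oxetan-3-olate (not isolated) | [Li+].[O-]C1(CC(=O)c2ccc(O[Si](C)(C)C(C)(C)C)c(OC)c2)COC1 | intermediate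
6 | tertiary mesylate, 3-{2-[4-(tert-butyldimethylsilyloxy)-3-methoxyphenyl]-2-oxoethyl}oxetan-3-yl methanesulfonate (not isolated) | CS(=O)(=O)OC1(CC(=O)c2ccc(O[Si](C)(C)C(C)(C)C)c(OC)c2)COC1 | intermediate
7 | 1-[4-(tert-butyldimethylsilyloxy)-3-methoxyphenyl]-2-(oxetan-3-ylidene)ethan-1-one | O=C(C=C1COC1)c1ccc(O[Si](C)(C)C(C)(C)C)c(OC)c1 | intermediate
8 | 1-[4-(tert-butyldimethylsilyloxy)-3-methoxyphenyl]-2-(oxetan-3-yl)ethan-1-one | O=C(CC1COC1)c1ccc(O[Si](C)(C)C(C)(C)C)c(OC)c1 | intermediate
9 | isovanillin, 3-hydroxy-4-methoxybenzaldehyde | O=Cc1ccc(OC)c(O)c1 | starting material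
10 | 3-(tert-butyldimethylsilyloxy)-4-methoxybenzaldehyde | O=Cc1ccc(OC)c(O[Si](C)(C)C(C)(C)C)c1 | intermediate
11 | lithium (Z)-enolate of 8, lithium (Z)-1-[4-(tert-butyldimethylsilyloxy)-3-methoxyphenyl]-2-(oxetan-3-yl)ethen-1-olate (not isolated) | [Li+].[O-]/C(=C\C1COC1)c1ccc(O[Si](C)(C)C(C)(C)C)c(OC)c1 | intermediate
12 | lithium aldolate, lithium 1-[3-(tert-butyldimethylsilyloxy)-4-methoxyphenyl]-3-[4-(tert-butyldimethylsilyloxy)-3-methoxyphenyl]-2-(oxetan-3-yl)-3-oxopropan-1-olate, racemic mixture of diastereomers (not isolated) | [Li+].[O-]C(c1ccc(OC)c(O[Si](C)(C)C(C)(C)C)c1)C(C1COC1)C(=O)c1ccc(O[Si](C)(C)C(C)(C)C)c(OC)c1 | intermediate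
13 | benzylic mesylate, 1-[3-(tert-butyldimethylsilyloxy)-4-methoxyphenyl]-3-[4-(tert-butyldimethylsilyloxy)-3-methoxyphenyl]-2-(oxetan-3-yl)-3-oxopropyl methanesulfonate, racemic mixture of diastereomers (not isolated) | CS(=O)(=O)OC(c1ccc(OC)c(O[Si](C)(C)C(C)(C)C)c1)C(C1COC1)C(=O)c1ccc(O[Si](C)(C)C(C)(C)C)c(OC)c1 | intermediate
14 | (E)-1-[4-(tert-butyldimethylsilyloxy)-3-methoxyphenyl]-3-[3-(tert-butyldimethylsilyloxy)-4-methoxyphenyl]-2-(oxetan-3-yl)prop-2-en-1-one | O=C(c1ccc(O[Si](C)(C)C(C)(C)C)c(OC)c1)/C(=C/c1ccc(OC)c(O[Si](C)(C)C(C)(C)C)c1)C1COC1 | intermediate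
15 | (E)-1-(4-hydroxy-3-methoxyphenyl)-3-(3-hydroxy-4-methoxyphenyl)-2-(oxetan-3-yl)prop-2-en-1-one | O=C(c1ccc(O)c(OC)c1)/C(=C/c1ccc(OC)c(O)c1)C1COC1 | intermediate
16 | [(3R)-7-hydroxy-3-(hydroxymethyl)-6-methoxy-3,4-dihydronaphthalen-2-yl](4-hydroxy-3-methoxyphenyl)methanone | COc1cc(C(=O)C2=Cc3cc(O)c(OC)cc3C[C@H]2CO)ccc1O | target

Total step count: 7
Longest linear sequence: 6 steps (steps 1, 2, 3, 5, 6, 7); step 4 is a one-step side branch.

Steps most likely to fail

1. Step 7 (Proposed new method). The catalyst pocket may discriminate poorly between the two enantiotopic CH2 arms. The activated oxetane may also be diverted by the ketone oxygen or by a phenol oxygen of a second molecule, or the enone-conjugated arene may attack too slowly. Fallback with known chemistry: setting out from 15, ring B is closed without enantiocontrol by a Lewis acid-catalysed intramolecular Friedel–Crafts opening of the oxetane (Sc(OTf)3, CH2Cl2, rt). This should give the racemic dihydronaphthalene ketone F1. Preparative HPLC on a chiral stationary phase (amylose tris(3,5-dimethylphenylcarbamate), hexane/iPrOH) then separates the enantiomers, and the (R)-enantiomer rejoins the route as 16.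

2. Step 5. The hindered lithium aldolate may revert by retro-aldol cleavage before it is trapped, enolisation of the α-branched ketone may be incomplete, or the elimination may give an E/Z mixture. Fallback: setting out from 7 and 10 (step 3 is then not needed), 7 is reduced in the conjugate sense with [(Ph3P)CuH]6 in toluene/THF at −40 °C. The copper enolate, formed without strong base, is trapped by 10 added afterwards (reductive aldol), and aqueous NH4Cl work-up should give the isolated β-hydroxy ketone F2 as a mixture of diastereomers. Mesylation (MsCl, Et3N, CH2Cl2, 0 °C) converts it into 13, where the fallback rejoins the route, and 13 is eliminated with DBU to 14 as in step 5. Any Z-isomer is equilibrated to the E-isomer with catalytic I2 in CH2Cl2 under visible light.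

3. Step 2. The tertiary aldolate may undergo retro-aldol cleavage or be sulfonylated incompletely, and oxetan-3-one may self-condense under the basic conditions. Fallback: setting out from 2, α-bromination with PhNMe3Br3 in THF gives the phenacyl bromide F3. PPh3 in toluene converts it into the phosphonium bromide F4, and aqueous NaOH/CH2Cl2 gives the acyl-stabilised ylide F5. Wittig olefination of 3 with F5 in CH2Cl2 at rt, a known reaction of oxetan-3-one with stabilised ylides, then gives 7 under neutral conditions.

Further compounds
F1 | step 7 | racemic [7-hydroxy-3-(hydroxymethyl)-6-methoxy-3,4-dihydronaphthalen-2-yl](4-hydroxy-3-methoxyphenyl)methanone | COc1cc(C(=O)C2=Cc3cc(O)c(OC)cc3CC2CO)ccc1O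
F2 | step 5 | 3-[3-(tert-butyldimethylsilyloxy)-4-methoxyphenyl]-1-[4-(tert-butyldimethylsilyloxy)-3-methoxyphenyl]-3-hydroxy-2-(oxetan-3-yl)propan-1-one, racemic mixture of diastereomers | OC(c1ccc(OC)c(O[Si](C)(C)C(C)(C)C)c1)C(C1COC1)C(=O)c1ccc(O[Si](C)(C)C(C)(C)C)c(OC)c1
F3 | step 2 | 2-bromo-1-[4-(tert-butyldimethylsilyloxy)-3-methoxyphenyl]ethan-1-one | O=C(CBr)c1ccc(O[Si](C)(C)C(C)(C)C)c(OC)c1
F4 | step 2 | {2-[4-(tert-butyldimethylsilyloxy)-3-methoxyphenyl]-2-oxoethyl}triphenylphosphonium bromide | [Br-].O=C(C[P+](c1ccccc1)(c1ccccc1)c1ccccc1)c1ccc(O[Si](C)(C)C(C)(C)C)c(OC)c1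
F5 | step 2 | 1-[4-(tert-butyldimethylsilyloxy)-3-methoxyphenyl]-2-(triphenyl-λ5-phosphanylidene)ethan-1-one | O=C(C=P(c1ccccc1)(c1ccccc1)c1ccccc1)c1ccc(O[Si](C)(C)C(C)(C)C)c(OC)c1
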